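**Retrosynthetic overview**

1. The target is a 4β→8 dimer of one monomer, (2R,3R)-2,3-cis-flavan-3,5,7-triol (upper unit rings A/C, lower unit rings D/F, phenyl rings B/E). The last skeletal cut is the interflavan bond C4(ring C)–C8(ring D), made from a C4 cation and a C8-nucleophilic monomer, followed by global debenzylation.
2. Both partners come from one enol ether, (2R)-3,5,7-tris(benzyloxy)-2-phenyl-2H-chromene. Syn hydroboration of its C3=C4 bond sets C3 and puts OH on C4 (electrophile); removal of that OH gives the nucleophile.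
3. Key disconnection: C3–C4 of the pyran ring (ring F, and identically ring C). It is closed by a titanium-alkylidene carbonyl–olefin metathesis (olefinic-ester cyclization) of an acyclic aryl ether of benzyl mandelate.
4. Enabling feature: C3 lies between the O1–C2(H)Ph unit and the benzylic C4 on C4a of the phloroglucinol ring. C3 can therefore be the ester carbonyl of a chiral-pool mandelate and C4 the terminus of a vinyl group ortho to the C8a–O1 ether, so the two carbons are held within reach and C2 later steers C3 and C4.
5. Ring order: the aromatic rings are bought; the pyran ring is closed at C3–C4 (step 4); two monomers are joined C4–C8 (step 7).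

Key step: step 4

Assumption: the SMILES is read as the 4β→8 dimer with (2R,3R) in both units and (4R) at the upper C4 (2,3-cis, 3,4-trans); 3,5-bis(benzyloxy)phenol and benzyl (S)-mandelate are treated as purchasable.

**Step 1**
Reactants: 1 3,5-bis(benzyloxy)phenol; 2 formaldehyde (as paraformaldehyde)
Product: 3 4,6-bis(benzyloxy)-2-hydroxybenzaldehyde
Conditions: MgCl2, Et3N, (CH2O)n, MeCN, reflux
Reagents that add atoms: formaldehyde (paraformaldehyde) 2, C=O
Why: Magnesium phenoxide-directed ortho-formylation (Casnati–Skattebøl type), in which formaldehyde is delivered inside the magnesium chelate to a position ortho to the free OH (both ortho positions of 1 are equivalent) and the salicyl alcohol is oxidized in situ by a second formaldehyde through Oppenauer-type hydride transfer; no stereocenter is formed.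

**Step 2**
Reactants: 3 4,6-bis(benzyloxy)-2-hydroxybenzaldehyde; 4 methyltriphenylphosphonium bromide
Product: 5 3,5-bis(benzyloxy)-2-vinylphenol
Conditions: Ph3PCH3Br (2.5 equiv), KOtBu (2.5 equiv), THF, 0 °C → rt
Reagents that add atoms: methyltriphenylphosphonium bromide 4, C[P+](c1ccccc1)(c1ccccc1)c1ccccc1.[Br-]
Why: Wittig methylenation, in which the excess of non-stabilized ylide compensates for deprotonation of the phenol and still olefinates the aldehyde of the phenoxide; no stereocenter is formed.

**Step 3**
Reactants: 5 3,5-bis(benzyloxy)-2-vinylphenol; 6 benzyl (S)-mandelate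
Product: 7 benzyl (2R)-2-[3,5-bis(benzyloxy)-2-vinylphenoxy]-2-phenylacetate
Conditions: PPh3, DIAD, toluene, 0 °C → rt
Reagents that add atoms: none
Why: Mitsunobu etherification, an SN2 displacement of the activated secondary alcohol of 6 by the phenoxide of 5 with inversion, so that the (S)-mandelate should give the (R)-configured C2 that both flavan units need.

**Step 4**
Reactants: 7 benzyl (2R)-2-[3,5-bis(benzyloxy)-2-vinylphenoxy]-2-phenylacetate
Product: 9 (2R)-3,5,7-tris(benzyloxy)-2-phenyl-2H-chromene, via titanium benzylidene 8 (not isolated)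
Conditions: CH3CHBr2, TiCl4, Zn, PbCl2 (cat.), TMEDA, THF/CH2Cl2, 65 °C
Reagents that add atoms: none
Why: The ethylidene reagent formed from CH3CHBr2, Zn and TiCl4 should exchange with the terminal vinyl group of 7 by [2+2] cycloaddition and cycloreversion, releasing propene and placing the titanium alkylidene on C4 (8); 8 then adds across the ester carbonyl C3=O and the oxatitanacyclobutane collapses to the C3=C4 enol ether and TiOCl2. The closest known reaction type is the olefinic-ester cyclization with Takai–Utimoto titanium alkylidenes (tandem olefin metathesis and carbonyl olefination), with the stepwise ester methylenation and enol ether–olefin ring-closing metathesis as its two-pot relative. The pyran ring closes as a six-membered ring by intramolecular carbonyl olefination, a formal ring-closing carbonyl–olefin metathesis between C4 and C3, which the aromatic ring holds ortho to each other through C4a and C8a–O1. No stereocenter is created: C2, set in step 3, should be carried through because the reagent is non-basic and TMEDA buffers its Lewis acidity, and the alkene geometry is fixed by the ring. The selectivity needed is alkylidene exchange at the monosubstituted alkene before ethylidenation of the hindered, α-branched ester; even if the order is reversed, the acyclic ethylidene enol ether remains a competent substrate for the same ring closure. In one operation the step should deliver the complete, correctly oxygenated C6–C3–C6 heterocycle that serves as both halves of the target, with the C3=C4 enol ether as the single handle from which C3, C4 and the interflavan bond are later set.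

**Step 5**
Reactants: 9 (2R)-3,5,7-tris(benzyloxy)-2-phenyl-2H-chromene
Product: 11 (2R,3R,4S)-3,5,7-tris(benzyloxy)-2-phenylchroman-4-ol, via C4 alkylborane 10 (not isolated)
Conditions: BH3·THF, THF, 0 °C; then NaOH, H2O2, 0 °C → rt
Reagents that add atoms: hydrogen peroxide, OO
Why: Hydroboration–oxidation of a cyclic enol ether, in which boron should go to C4 (β to the benzyloxy group and the less substituted alkene carbon) and hydrogen to C3 in a syn addition to the face opposite the 2-phenyl group (turned pseudoaxial by allylic 1,2-strain with 3-OBn), setting C3 (R, 2,3-cis) and C4 (S, 3,4-trans), with C–B oxidation proceeding with retention.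

**Step 6**
Reactants: 11 (2R,3R,4S)-3,5,7-tris(benzyloxy)-2-phenylchroman-4-ol
Product: 13 (2R,3R)-3,5,7-tris(benzyloxy)-2-phenylchromane, via C4 cation trifluoroacetate 12 (not isolated)
Conditions: Et3SiH (excess), CF3CO2H, CH2Cl2, −40 °C
Reagents that add atoms: none
Why: Ionic hydrogenation (benzylic deoxygenation), in which CF3CO2H ionizes the 4-OH to the C4 benzylic cation, present as its trifluoroacetate ion pair 12 and stabilized by the ortho and para oxygens O1, O5 and O7 of the aromatic ring, and the excess silane should transfer hydride to C4 faster than any arene can capture the cation; C2 and C3 are not touched.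

**Step 7**
Reactants: 11 (2R,3R,4S)-3,5,7-tris(benzyloxy)-2-phenylchroman-4-ol; 13 (2R,3R)-3,5,7-tris(benzyloxy)-2-phenylchromane (4 equiv)
Product: 15 (2R,3R,4R)-3,5,7-tris(benzyloxy)-2-phenyl-4-[(2R,3R)-3,5,7-tris(benzyloxy)-2-phenylchroman-8-yl]chromane, via C4 cation triflate 14 (not isolated)
Conditions: TMSOTf (cat.), 4 Å MS, CH2Cl2, −78 → −30 °C
Reagents that add atoms: none
Why: Acid-promoted Friedel–Crafts-type flavan-4-ol/flavan condensation (the standard interflavan coupling), in which TMSOTf ionizes the 4-OH of 11 with loss of water to the C4 benzylic cation, here paired with triflate (14), and this cation should be attacked by C8 of 13, the most nucleophilic ring position, on the face anti to the pseudoaxial 3-OBn group, giving the 3,4-trans (4R) bond, while the excess of 13 suppresses attack on ring A of the product.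

**Step 8**
Reactants: 15 (2R,3R,4R)-3,5,7-tris(benzyloxy)-2-phenyl-4-[(2R,3R)-3,5,7-tris(benzyloxy)-2-phenylchroman-8-yl]chromane
Product: 16 (2R,3R,4R)-2-phenyl-4-[(2R,3R)-3,5,7-trihydroxy-2-phenylchroman-8-yl]chromane-3,5,7-triol
Conditions: H2 (1 atm), Pd(OH)2/C, THF/MeOH/H2O, rt
Reagents that add atoms: none
Why: Hydrogenolysis of the six benzyl ethers over Pd(OH)2/C, under which the ring C2–O1 bonds and the C4–C8 bond of flavan benzyl ethers should survive; no stereocenter is changed.

**Compound list**

1 | 3,5-bis(benzyloxy)phenol | Oc1cc(OCc2ccccc2)cc(OCc2ccccc2)c1 | starting material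
2 | formaldehyde (used as paraformaldehyde) | C=O | starting material
3 | 4,6-bis(benzyloxy)-2-hydroxybenzaldehyde | O=Cc1c(O)cc(OCc2ccccc2)cc1OCc1ccccc1 | intermediate
4 | methyltriphenylphosphonium bromide | C[P+](c1ccccc1)(c1ccccc1)c1ccccc1.[Br-] | starting material
5 | 3,5-bis(benzyloxy)-2-vinylphenol | C=Cc1c(O)cc(OCc2ccccc2)cc1OCc1ccccc1 | intermediate
6 | benzyl (S)-mandelate | O[C@H](C(=O)OCc1ccccc1)c1ccccc1 | starting material
7 | benzyl (2R)-2-[3,5-bis(benzyloxy)-2-vinylphenoxy]-2-phenylacetate | C=Cc1c(O[C@@H](C(=O)OCc2ccccc2)c2ccccc2)cc(OCc2ccccc2)cc1OCc1ccccc1 | intermediate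
8 | titanium benzylidene of 7 at C4, Cl2Ti=CH–aryl (not isolated; TMEDA ligands omitted) | Cl[Ti](Cl)=Cc1c(O[C@@H](C(=O)OCc2ccccc2)c2ccccc2)cc(OCc2ccccc2)cc1OCc1ccccc1 | intermediate
9 | (2R)-3,5,7-tris(benzyloxy)-2-phenyl-2H-chromene | C(c1ccccc1)OC1=Cc2c(OCc3ccccc3)cc(OCc3ccccc3)cc2O[C@@H]1c1ccccc1 | intermediate
10 | C4 alkylborane, (2R,3R,4S)-3,5,7-tris(benzyloxy)-2-phenylchroman-4-ylborane (not isolated) | O(Cc1ccccc1)c1cc(OCc2ccccc2)c2c(c1)O[C@H](c1ccccc1)[C@H](OCc1ccccc1)[C@H]2B | intermediate
11 | (2R,3R,4S)-3,5,7-tris(benzyloxy)-2-phenylchroman-4-ol (2,3-cis, 3,4-trans) | O(Cc1ccccc1)c1cc(OCc2ccccc2)c2c(c1)O[C@H](c1ccccc1)[C@H](OCc1ccccc1)[C@H]2O | intermediate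
12 | C4 benzylic cation of (2R,3R)-3,5,7-tris(benzyloxy)-2-phenylchromane as its trifluoroacetate ion pair (not isolated) | O(Cc1ccccc1)c1cc(OCc2ccccc2)c2c(c1)O[C@H](c1ccccc1)[C@H](OCc1ccccc1)[CH+]2.[O-]C(=O)C(F)(F)F | intermediate
13 | (2R,3R)-3,5,7-tris(benzyloxy)-2-phenylchromane (2,3-cis) | O(Cc1ccccc1)c1cc(OCc2ccccc2)c2c(c1)O[C@H](c1ccccc1)[C@H](OCc1ccccc1)C2 | intermediate
14 | C4 benzylic cation of (2R,3R)-3,5,7-tris(benzyloxy)-2-phenylchromane as its triflate ion pair (not isolated) | O(Cc1ccccc1)c1cc(OCc2ccccc2)c2c(c1)O[C@H](c1ccccc1)[C@H](OCc1ccccc1)[CH+]2.[O-]S(=O)(=O)C(F)(F)F | intermediate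
15 | (2R,3R,4R)-3,5,7-tris(benzyloxy)-2-phenyl-4-[(2R,3R)-3,5,7-tris(benzyloxy)-2-phenylchroman-8-yl]chromane | O(Cc1ccccc1)c1cc(OCc2ccccc2)c2c(c1)O[C@H](c1ccccc1)[C@H](OCc1ccccc1)[C@H]2c1c(OCc2ccccc2)cc(OCc2ccccc2)c2c1O[C@H](c1ccccc1)[C@H](OCc1ccccc1)C2 | intermediate
16 | (2R,3R,4R)-2-phenyl-4-[(2R,3R)-3,5,7-trihydroxy-2-phenylchroman-8-yl]chromane-3,5,7-triol | Oc1cc(O)c2c(c1)O[C@H](c1ccccc1)[C@H](O)[C@H]2c1c(O)cc(O)c2c1O[C@H](c1ccccc1)[C@H](O)C2 | target

**Step count and risks**

Total step count: 8. Longest linear sequence: 8 steps (1 → 16; 11 is used twice, once as the electrophile and once as the source of 13).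

Steps most likely to fail:

Step 4. The titanium ethylidene may olefinate the ester before it engages the ortho,ortho-disubstituted vinyl group and stop at an acyclic enol ether, or C2 may epimerize in the warm amine-containing medium. Fallback: setting out from 7, the ester carbonyl is first methylenated with the Tebbe reagent Cp2Ti(μ-Cl)(μ-CH2)AlMe2 (THF/pyridine, −40 °C → rt) to give the acyclic enol ether 1,5-bis(benzyloxy)-3-{[(1R)-2-(benzyloxy)-1-phenylprop-2-en-1-yl]oxy}-2-vinylbenzene F1. F1 is then closed in a separate ruthenium-catalysed enol ether–olefin ring-closing metathesis (second-generation Grubbs catalyst (H2IMes)(PCy3)Cl2Ru=CHPh, toluene, 70 °C) with loss of ethylene. This comes back to the route at 9.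

Step 5. Boron may be delivered to C3 instead of C4, the borane may add to the face syn to the phenyl group, or the trans-β-benzyloxy alkylborane may eliminate before it is oxidized. Fallback: setting out from 9, the enol ether is hydrolysed (oxalic acid, wet THF) to (2R)-5,7-bis(benzyloxy)-2-phenylchroman-3-one F2. F2 is reduced with LiBH(s-Bu)3 (THF, −78 °C, hydride anti to the 2-phenyl group) to the cis alcohol (2R,3R)-5,7-bis(benzyloxy)-2-phenylchroman-3-ol F3, and benzylation (NaH, BnBr, DMF) comes back to the route at 13. The electrophile is then made from 13 by benzylic oxidation with DDQ in the presence of 2-ethoxyethanol (CH2Cl2, rt), giving (2R,3R,4S)-3,5,7-tris(benzyloxy)-4-(2-ethoxyethoxy)-2-phenylchromane F4. Under the TMSOTf conditions of step 7, F4 ionizes with loss of 2-ethoxyethanol to the cation triflate 14 and so replaces 11 in that step; the route is rejoined at 15.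

Step 7. The cation may be captured by ring A of the product, so that the chain grows to oligomers, or it may attack C6 instead of C8 of 13. Fallback: setting out from 11, C8 of ring A is capped with bromine (NBS, CH2Cl2, −78 °C) to give (2R,3R,4S)-3,5,7-tris(benzyloxy)-8-bromo-2-phenylchroman-4-ol F5. Coupling of F5 with a near-equimolar amount of 13 under the same acid catalysis gives the capped dimer (2R,3R,4S)-3,5,7-tris(benzyloxy)-8-bromo-2-phenyl-4-[(2R,3R)-3,5,7-tris(benzyloxy)-2-phenylchroman-8-yl]chromane F6 (same 4β geometry as 15; the descriptor changes with the bromine), whose upper ring A should no longer act as a nucleophile. Hydrogenolysis with H2, Pd(OH)2/C and Et3N removes the bromine together with the benzyl groups and comes back to the route at 16.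

**Further compounds**

F1 | step 4 | 1,5-bis(benzyloxy)-3-{[(1R)-2-(benzyloxy)-1-phenylprop-2-en-1-yl]oxy}-2-vinylbenzene | C=Cc1c(O[C@@H](C(=C)OCc2ccccc2)c2ccccc2)cc(OCc2ccccc2)cc1OCc1ccccc1
F2 | step 5 | (2R)-5,7-bis(benzyloxy)-2-phenylchroman-3-one | O(Cc1ccccc1)c1cc(OCc2ccccc2)c2c(c1)O[C@H](c1ccccc1)C(=O)C2
F3 | step 5 | (2R,3R)-5,7-bis(benzyloxy)-2-phenylchroman-3-ol | O(Cc1ccccc1)c1cc(OCc2ccccc2)c2c(c1)O[C@H](c1ccccc1)[C@H](O)C2
F4 | step 5 | (2R,3R,4S)-3,5,7-tris(benzyloxy)-4-(2-ethoxyethoxy)-2-phenylchromane | O(Cc1ccccc1)c1cc(OCc2ccccc2)c2c(c1)O[C@H](c1ccccc1)[C@H](OCc1ccccc1)[C@H]2OCCOCC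
F5 | step 7 | (2R,3R,4S)-3,5,7-tris(benzyloxy)-8-bromo-2-phenylchroman-4-ol | O(Cc1ccccc1)c1cc(OCc2ccccc2)c2c(c1Br)O[C@H](c1ccccc1)[C@H](OCc1ccccc1)[C@H]2O
F6 | step 7 | (2R,3R,4S)-3,5,7-tris(benzyloxy)-8-bromo-2-phenyl-4-[(2R,3R)-3,5,7-tris(benzyloxy)-2-phenylchroman-8-yl]chromane | O(Cc1ccccc1)c1cc(OCc2ccccc2)c2c(c1Br)O[C@H](c1ccccc1)[C@H](OCc1ccccc1)[C@H]2c1c(OCc2ccccc2)cc(OCc2ccccc2)c2c1O[C@H](c1ccccc1)[C@H](OCc1ccccc1)C2
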